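The zeta run carried the same starting material, free catalyst and impurity as the two flasks below, at Wednesday's temperature, so I began from it and counted turnovers.

common to all: free catalyst 0.25 µM; impurity 0.15 µM
- zeta: starting material 0.50 mM (in portions, 3); partner 0.17 mM; temperature 100 °C; run made earlier; portions every 15 s
- Monday's: starting material 0.50 mM; partner 0.350 mM; temperature 115 °C; everything together at the start; time 8.0 min
- Wednesday's: starting material 0.50 mM (in portions, 3); partner 0.350 mM; temperature 100 °C; the portions of starting material follow each other after 15 s, the first at the start; time 12 min

zeta run (percent of the starting material charged)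

| time / min | target / % | starting material / % |
|---|---|---|
| 0.500 | 3.9 | 62.8 |
| 1.00 | 7.6 | 91.0 |
| 1.33 | 10.6 | 88.9 |
| 2.00 | 15.6 | 85.3 |
| 2.50 | 20.1 | 81.3 |

(each reading ± 0.5 percentage points)

- the earlier runs do not show what temperature does; that part of a forecast is a guess

* the winner by amount of target, in percent of the starting material charged; "neither" if no more than 2 percentage points parts them (Monday's / Wednesday's / neither)
* how much target is there at the end, in percent of the starting material charged: Monday's
* how much target is there at the end, in percent of the starting material charged: Wednesday's

I supposed one partner used per target formed, and one free catalyst lost per impurity. In both flasks partner is then the limiting reagent, and I reckoned in fractions of the charge of starting material: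

ceiling on target = partner / starting material = 70.0%

working catalyst = (free catalyst − impurity) / starting material = 0.0200%

ceiling / working catalyst = 3500

That count, the rounds each working catalyst must make before target stands at the ceiling, is the turnovers needed.

In the zeta run target rose from 3.9% at 0.500 min to 20.1% at 2.50 min, a pace of 0.0810 min⁻¹ as a fraction of the charge, and so 405 min⁻¹ in turnovers.

Then I turned the question round. For the two to part, one flask must stop more than 2 percentage points short of the ceiling while the other reaches it, which means under 3400 turnovers. Wednesday's would have to run below 283 min⁻¹, and the zeta pace is faster than that, provided it holds as partner falls. Monday's would have to run below 425 min⁻¹, which is faster than the zeta pace. Monday's therefore needs a gain of 1.05 over the zeta pace, with its 115 °C and its single charge as the differences, and the earlier runs do not show what temperature does. I took that small gain as likely, and expected both flasks near the ceiling.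

The forecast said neither, with 69% (60% to 71%) for Monday's and 69% (63% to 71%) for Wednesday's: “Both end near the cap.”

Monday's flask gave 69.9% and Wednesday's flask gave 69.8%, less than 2 points apart, so the answer to which gave more is neither. At 12.0 min Wednesday's held 0.22% of its partner. Its target, divided by the working catalyst, counts 3490 turnovers against the 3500 needed.

    starting material + free catalyst → catalyst intermediate A (k = 1.20 × 10⁵ L mol⁻¹ s⁻¹, Ea = 10.0 kJ mol⁻¹)
    catalyst intermediate A → catalyst intermediate B (k = 170 s⁻¹, Ea = 83.0 kJ mol⁻¹)
    partner + catalyst intermediate B → catalyst intermediate C (k = 2.20 × 10⁵ L mol⁻¹ s⁻¹, Ea = 12.0 kJ mol⁻¹)
    catalyst intermediate C → free catalyst + target (k = 11.0 s⁻¹, Ea = 74.0 kJ mol⁻¹)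
    free catalyst + impurity → spent catalyst (k = 3.70 × 10⁷ L mol⁻¹ s⁻¹, Ea = 21.0 kJ mol⁻¹)
    (constants at 100 °C)

A neighbour of Monday's was charged with 2.0 mM of starting material and the same partner. The same 3500 turnovers now come to 17.5% of the larger charge. That neighbour gave 17.5% at 8.00 min, with 0.019% of its partner left.

The runs were computed for an exercise.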